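You cannot wait Friday's flask up to full conversion: between 72.0 h and 120 h its target reading crept from 78.5% to 79.3%, which stands 20.7% of the starting material short of it. Free catalyst turns starting material into target through catalyst intermediate A, and second substrate into second product through catalyst intermediate B. From intermediate B, catalyst can leave as trapped intermediate or spent catalyst, and second substrate also condenses with itself.

common to all: starting material 0.025 M; free catalyst 2.5 mol%
- Friday's: second substrate 2 equiv; capture agent 2.5 mM; temperature 100 °C; the very flask that is asked about, followed so far
- Wednesday's: second substrate 2 equiv; capture agent 2.5 mM; temperature 106 °C; run made earlier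
- flask: second substrate 2.00 equiv; capture agent 2.50 mM; temperature 100 °C; time 8.0 d

| Friday's: time / h | Friday's: target / % | Wednesday's: time / h | Wednesday's: target / % |
|---|---|---|---|
| 10.0 | 57.8 | 10.0 | 69.9 |
| 15.0 | 65.7 | 15.0 | 76.3 |
| 25.0 | 72.4 | 25.0 | 80.5 |
| 40.0 | 75.2 | 40.0 | 83.0 |
| 72.0 | 78.5 | 72.0 | 85.0 |
| 120 | 79.3 | 120 | 85.0 |

(readings scatter by 0.5 percentage points)

- alpha: at 8.0 d raise the temperature by 15 K, then wait 15 d
- delta: change nothing and wait 15 d more
- epsilon: at 8.0 d add free catalyst, 50.0% of the amount charged, then wait 15 d
- beta: at 8.0 d take out 90% of the target then present, then wait 15 d

* target, in percent of the starting material first charged, at 8.0 d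
* the option that brings most further target ("none" if no option brings more than 2 percentage points) (alpha / delta / epsilon / beta / none)
* target present, with what was taken out counted in, in percent of the starting material first charged, after epsilon
* target present, with what was taken out counted in, in percent of the starting material first charged, after beta

- what is taken out of target is counted as made
- the analysis behind the earlier runs scatters by 0.5 percentage points, standard deviation
- steps under discussion: starting material + free catalyst <-> catalyst intermediate A; catalyst intermediate A -> free catalyst + target; second substrate + free catalyst <-> catalyst intermediate B; catalyst intermediate B -> free catalyst + second product; catalyst intermediate B + capture agent -> trapped intermediate; catalyst intermediate B -> spent catalyst; 2 second substrate -> self-condensation product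
- additions bring no volume worth counting

The step to target runs one way, so I read the stop in both runs, with target short of full conversion, as a stop of the catalyst, not an equilibrium. I take the starting material to fall pseudo-first-order at a given amount of working catalyst, so I count in powers of ten. Call the decades a charge buys the base-ten logarithm of starting material charged over starting material left at the stop. Friday's flask reads 0.684, and Wednesday's flask, with the same charges but hotter, reads 0.824.

Decades are pace times working life. Over the first 10.0 h, Friday's pace reads 0.0375 h⁻¹ and Wednesday's 0.0521 h⁻¹, which gives working lives of 18.3 h and 15.8 h. Wednesday's flask ends higher because its pace rose by a factor of 1.39, more than its life shrank, a factor of 1.16.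

Waiting, heating and taking target out add no catalyst, so I back epsilon. If decades follow the charge, the flask reaches 1.03 decades, which means 90.6% target, a gain of 11 percentage points, more than the 2 points needed.

The forecast says 79.7% now, epsilon as best, 95% after epsilon and 79.8% after beta. Its epsilon figure stands above mine, on the ground that “added catalyst should live longer”.

The flask reads 79.3% at 8.0 d, and beta ends at 79.6%. Epsilon ends at 100%, a gain of 21 points, far more than alpha's 0.43 points, delta's 0.29 points or beta's 0.29 points.

    starting material + free catalyst ⇌ catalyst intermediate A (K = 89.3 L mol⁻¹, k = 29300 L mol⁻¹ h⁻¹, Ea = 72.0 kJ mol⁻¹, ΔH = −31.0 kJ mol⁻¹)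
    catalyst intermediate A → free catalyst + target (k = 21.7 h⁻¹, Ea = 98.0 kJ mol⁻¹)
    second substrate + free catalyst ⇌ catalyst intermediate B (K = 170 L mol⁻¹, k = 2160 L mol⁻¹ h⁻¹, Ea = 68.0 kJ mol⁻¹, ΔH = −24.0 kJ mol⁻¹)
    catalyst intermediate B → free catalyst + second product (k = 8.41 h⁻¹, Ea = 119 kJ mol⁻¹)
    catalyst intermediate B + capture agent → trapped intermediate (k = 271 L mol⁻¹ h⁻¹, Ea = 83.0 kJ mol⁻¹)
    catalyst intermediate B → spent catalyst (k = 0.158 h⁻¹, Ea = 113 kJ mol⁻¹)
    2 second substrate → self-condensation product (k = 8.07 L mol⁻¹ h⁻¹, Ea = 90.0 kJ mol⁻¹)
    (constants at 100 °C)

My lower figure already passed the 2 points mark, so the choice stood whichever epsilon figure held. In the flask at 192 h, second substrate stood at 0.59% of its charge and capture agent at 80%. The neighbour charged 4.2 mol% of free catalyst should buy 1.15 decades, leaving 7.08%. It leaves 1.7% of its starting material at 192 h, which is 1.77 decades, with target at 98.3%.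

The runs come from a simulation from invented constants; noise was put on by code.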